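Target (germacrane numbering): ten-membered ring C1–C10 with olefins C1=C10 and C4=C5, cis-fused at C6/C7 to the α-methylene-γ-lactone O6–C12(=O)–C11(=C13)–C7; O8 angelate, C14 formyl on C10, C15 hydroxymethyl on C4.
Feature used: C7 carries C11 and lies between the oxygen-bearing carbons C6 and C8. Key disconnection: C7–C11 by rear-side opening of a trans C7–C8 epoxide by a phosphonoacetate carbanion held on O6 (the epoxide oxygen becomes O8), then C11=C13 with formaldehyde; the lactone is the first ring formed.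
Second disconnection, C1–C10 (ten-membered ring, formed last): C14 is carried from the start as a PMB-protected alcohol; its aldehyde becomes an enol silane whose C10 adds to the C1 dimethyl acetal, and loss of methanol gives the C1=C10 enal. A non-stabilised C10 ylide is avoided because it could not be made or formylated beside the methylene lactone and the C8 ester.
Open chain: C5–C6 by alkynide addition to a C6–C10–C14 enal; C4=C5 (C3 cis to C6) by O6-directed trans-hydroalumination/iodination and B-alkyl Suzuki coupling of the C1–C3 acetal unit; C7/C8 by Sharpless kinetic resolution; Mitsunobu esterification inverts C6 and attaches the tether.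

Key step: step 9

Remark: the target olefin C4=C5 has C3 cis to C6 (4E by the sequence rule, because C15 outranks C3); anti-carbometalation of propargyl alcohol followed by iodination would give the opposite arrangement, so the geometry is set through the C6 alkoxide instead. O15 is protected as the TBDPS ether. In open-chain names the undecane locants 1–10 are the ring locants and chain C11 is C14.

Step 1
Reactants: 1 prop-2-yn-1-ol (propargyl alcohol)
Product: 2 tert-butyl(diphenyl)(prop-2-yn-1-yloxy)silane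
Conditions: TBDPSCl, imidazole, DMF, 0 °C to rt
Reagents that add atoms: tert-butyl(chloro)diphenylsilane, CC(C)(C)[Si](Cl)(c1ccccc1)c1ccccc1
Why: Silyl ether formation of a primary alcohol with a silyl chloride and imidazole, the TBDPS group being chosen because it should stay on O15 through the acidic and Lewis acidic steps up to the last one.

Step 2
Reactants: 3 pent-4-en-1-ol
Product: 4 1-methoxy-4-[(pent-4-en-1-yloxy)methyl]benzene
Conditions: NaH, 4-methoxybenzyl chloride, Bu4NI (cat.), THF/DMF, 0 °C to rt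
Reagents that add atoms: 4-methoxybenzyl chloride, COc1ccc(CCl)cc1
Why: Williamson ether synthesis gives the PMB ether, which later frees O14 oxidatively without touching the silyl ether.

Step 3
Reactants: 4 1-methoxy-4-[(pent-4-en-1-yloxy)methyl]benzene
Product: 5 (E)-6-[(4-methoxybenzyl)oxy]hex-2-enal
Conditions: crotonaldehyde (5 equiv), second-generation Grubbs catalyst RuCl2(=CHPh)(PCy3)(H2IMes) (3 mol%), CH2Cl2, 40 °C
Reagents that add atoms: (E)-but-2-enal (crotonaldehyde), C/C=C/C=O
Why: Olefin cross-metathesis of a terminal olefin with excess crotonaldehyde should give the E-enal selectively, with propene as the only by-product.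

Step 4
Reactants: 2 tert-butyl(diphenyl)(prop-2-yn-1-yloxy)silane; 5 (E)-6-[(4-methoxybenzyl)oxy]hex-2-enal
Product: 7 racemic (E)-1-[(tert-butyldiphenylsilyl)oxy]-9-[(4-methoxybenzyl)oxy]non-5-en-2-yn-4-ol, via lithium alkynide 6 (not isolated)
Conditions: n-BuLi, THF, −78 °C; then 5, −78 °C; aqueous NH4Cl
Reagents that add atoms: none
Why: 1,2-Addition of a lithium alkynide to the enal carbonyl at low temperature joins C5 to C6 and should give the propargylic allylic alcohol without conjugate addition.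

Step 5
Reactants: 7 racemic (E)-1-[(tert-butyldiphenylsilyl)oxy]-9-[(4-methoxybenzyl)oxy]non-5-en-2-yn-4-ol
Product: 9 racemic (2Z,5E)-1-[(tert-butyldiphenylsilyl)oxy]-2-iodo-9-[(4-methoxybenzyl)oxy]nona-2,5-dien-4-ol, via cyclic sodium alkenylalanate 8 (not isolated)
Conditions: NaAlH2(OCH2CH2OMe)2, THF, 0 °C; EtOAc; then I2, THF, −78 °C
Reagents that add atoms: iodine, II
Why: Alkoxide-directed trans-hydroalumination of the propargylic alcohol delivers hydride to C5 and aluminium to C4 within a five-membered chelate, and iodine replaces aluminium with retention, so that iodine stands cis to C6 (Z-iodide) while the isolated E-olefin and the ethers are not touched.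

Step 6
Reactants: 9 racemic (2Z,5E)-iodo dienol; 10 3,3-dimethoxyprop-1-ene (acrolein dimethyl acetal)
Product: 12 racemic (4E,7E)-4-{[(tert-butyldiphenylsilyl)oxy]methyl}-1,1-dimethoxy-11-[(4-methoxybenzyl)oxy]undeca-4,7-dien-6-ol, via B-alkyl-9-BBN borane 11 (not isolated)
Conditions: 10, 9-BBN-H dimer, THF, 0 °C to rt; then 9, PdCl2(dppf), AsPh3, Cs2CO3, DMF/H2O, rt
Reagents that add atoms: none
Why: Anti-Markovnikov hydroboration of the acetal olefin and B-alkyl Suzuki–Miyaura coupling with the alkenyl iodide proceed with retention at C4, which places the C1–C3 chain cis to C6 (4E) as in the target, and the free hydroxyl is tolerated.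

Step 7
Reactants: 12 racemic (4E,7E)-dienol
Product: 13 (4E,6S,7S,8S)-4-{[(tert-butyldiphenylsilyl)oxy]methyl}-7,8-epoxy-1,1-dimethoxy-11-[(4-methoxybenzyl)oxy]undec-4-en-6-ol
Conditions: Ti(OiPr)4 (1.0 equiv), L-(+)-diisopropyl tartrate (1.2 equiv), t-BuOOH (0.5 equiv), 4 Å molecular sieves, CH2Cl2, −20 °C
Reagents that add atoms: tert-butyl hydroperoxide, CC(C)(C)OO
Why: Sharpless kinetic resolution, in which the titanium complex of the L-(+)-tartrate epoxidises the (6R)-alcohol (the spatial counterpart of the fast-reacting S enantiomer of simple alkenyl carbinols, the descriptor differing only because C5 outranks C7) at its E-disubstituted C7=C8 olefin to the 6,7-erythro (7S,8S)-epoxide, so that C7 and C8 are set by the reagent, while for this enantiomer C4=C5 is the mismatched olefin and also carries the C3 chain cis to the carbinol carbon, the pattern that reacts slowly, and the (6S)-alcohol is left behind.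

Step 8
Reactants: 13 (4E,6S,7S,8S)-epoxy alcohol; 14 2-(diethoxyphosphoryl)acetic acid (diethylphosphonoacetic acid)
Product: 15 (4E,6R,7R,8S)-4-{[(tert-butyldiphenylsilyl)oxy]methyl}-7,8-epoxy-1,1-dimethoxy-11-[(4-methoxybenzyl)oxy]undec-4-en-6-yl 2-(diethoxyphosphoryl)acetate
Conditions: PPh3, DIAD, THF, 0 °C to rt
Reagents that add atoms: none
Why: Mitsunobu esterification displaces the oxyphosphonium group by the acidic phosphonoacetic acid in an SN2 step, which inverts C6 to R and attaches the O6 tether in one operation without opening the epoxide (the C7 descriptor changes from S to R by the sequence rule only).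

Step 9
Reactants: 15 (4E,6R,7R,8S)-epoxy phosphonoacetate
Product: 17 (4S,5R)-5-[(1E)-2-{[(tert-butyldiphenylsilyl)oxy]methyl}-5,5-dimethoxypent-1-en-1-yl]-4-{(1S)-1-hydroxy-4-[(4-methoxybenzyl)oxy]butyl}-3-methylideneoxolan-2-one, via alpha-phosphono lactone 16 (not isolated)
Conditions: NaH (1.05 equiv), THF, 0 to 45 °C; then (CH2O)n, 0 °C to rt
Reagents that add atoms: formaldehyde (as paraformaldehyde), C=O
Why: Deprotonation of the phosphonoacetate CH2 gives a stabilised carbanion (C11) that attacks C7 of the trans-epoxide from the side opposite to the C7–O bond (intramolecular SN2), which forms C7–C11, closes the γ-lactone and releases the C8 alkoxide; this alkoxide is quenched by the acidic C11–H and the resulting phosphonate anion condenses with formaldehyde (Horner–Wadsworth–Emmons) to give C11=C13. The closest known reactions are the intermolecular opening of epoxides by phosphonoacetate anions to α-phosphono-γ-lactones followed by methylenation with formaldehyde, and the tethered Michael addition/methylenation of phosphonoacetate esters of γ-hydroxy enones. The lactone ring closes in the 5-exo-tet mode, the breaking C7–O bond lying outside the new ring. The one new stereocentre, C7, is set by inversion, so the (7R,8S)-epoxide fixes 7S and, with the unchanged 6R centre, the cis relation of C5 and C8 on the lactone, while C8 keeps its configuration because its C–O bond is not touched. The step needs attack at C7 and not at C8, and the O6 tether secures this because C7 is reached through a five-membered transition state and C8 only through a six-membered endo one, against the usual preference of free nucleophiles for the distal carbon. The methylenation runs through a weakly basic phosphonate anion, so the acetal, the silyl ether and the PMB ether should survive.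

Step 10
Reactants: 17 (6R,7S,8S)-hydroxy methylene lactone; 18 (Z)-2-methylbut-2-enoic acid (angelic acid)
Product: 20 (1S)-1-[(2R,3S)-2-[(1E)-2-{[(tert-butyldiphenylsilyl)oxy]methyl}-5,5-dimethoxypent-1-en-1-yl]-4-methylidene-5-oxooxolan-3-yl]-4-[(4-methoxybenzyl)oxy]butyl (2Z)-2-methylbut-2-enoate, via angelic 2,4,6-trichlorobenzoic anhydride 19 (not isolated)
Conditions: 18, 2,4,6-trichlorobenzoyl chloride, Et3N, toluene, rt; then 17, toluene, 80 °C
Reagents that add atoms: none
Why: Yamaguchi-type esterification through the mixed anhydride, run without a nucleophilic catalyst, acylates the C8 hydroxyl at the unhindered angeloyl carbonyl and is the variant that should avoid Z to E isomerisation of the angelate to the tiglate.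

Step 11
Reactants: 20 O8-angelate PMB ether
Product: 21 (1S)-1-[(2R,3S)-2-[(1E)-2-{[(tert-butyldiphenylsilyl)oxy]methyl}-5,5-dimethoxypent-1-en-1-yl]-4-methylidene-5-oxooxolan-3-yl]-4-hydroxybutyl (2Z)-2-methylbut-2-enoate
Conditions: DDQ, CH2Cl2/pH 7 buffer, 0 °C
Reagents that add atoms: none
Why: Oxidative cleavage of the 4-methoxybenzyl ether by DDQ (benzylic oxocarbenium ion, hydrolysed by water) frees the O14 alcohol and should leave the silyl ether, acetal, angelate and methylene lactone untouched.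

Step 12
Reactants: 21 C14 primary alcohol
Product: 22 (1S)-1-[(2R,3S)-2-[(1E)-2-{[(tert-butyldiphenylsilyl)oxy]methyl}-5,5-dimethoxypent-1-en-1-yl]-4-methylidene-5-oxooxolan-3-yl]-4-oxobutyl (2Z)-2-methylbut-2-enoate
Conditions: Dess–Martin periodinane, NaHCO3, CH2Cl2, 0 °C to rt
Reagents that add atoms: none
Why: Dess–Martin oxidation of the primary alcohol under buffered, non-basic conditions gives the C14 aldehyde without conjugate addition to the methylene lactone or isomerisation of the angelate.

Step 13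
Reactants: 22 C14 aldehyde with C1 dimethyl acetal
Product: 23 (1S)-4-[(tert-butyldimethylsilyl)oxy]-1-[(2R,3S)-2-[(1E)-2-{[(tert-butyldiphenylsilyl)oxy]methyl}-5,5-dimethoxypent-1-en-1-yl]-4-methylidene-5-oxooxolan-3-yl]but-3-en-1-yl (2Z)-2-methylbut-2-enoate (E/Z mixture at the enol ether)
Conditions: TBSOTf, Et3N (excess), CH2Cl2, −78 °C
Reagents that add atoms: tert-butyldimethylsilyl trifluoromethanesulfonate, CC(C)(C)[Si](C)(C)OS(=O)(=O)C(F)(F)F
Why: Soft enolisation of the aldehyde with a silyl triflate and a tertiary amine (silyl enol ether formation) makes C10 the only nucleophilic carbon, while at low temperature and with excess amine the dimethyl acetal should not be ionised.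

Step 14
Reactants: 23 C14 silyl enol ether with C1 dimethyl acetal
Product: 25 (1(10)E,4E,6R,7S,8S)-8-angeloyloxy-15-[(tert-butyldiphenylsilyl)oxy]-14-oxogermacra-1(10),4,11(13)-trien-6,12-olide, via beta-methoxy aldehyde 24 (not isolated)
Conditions: TMSOTf (0.2 equiv), CH2Cl2, −78 °C, slow addition of 23 to 1 mM; then DBU, −78 to 0 °C
Reagents that add atoms: none
Why: Mukaiyama-type aldol addition, in which the silyl triflate ionises the C1 acetal to an oxocarbenium ion that is captured by the C10 enol ether to close the ten-membered ring, followed by base-induced E1cB loss of methanol from the β-methoxy aldehyde to the conjugated enal with the formyl group trans to C2 (the more stable geometry and that of the target), the regiochemistry being fixed because only C14 is an enol ether and only C1 is an acetal, and aldehydes not reacting under these conditions.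

Step 15
Reactants: 25 O15-TBDPS ether of the target
Product: 26 (1(10)E,4E,6R,7S,8S)-8-angeloyloxy-15-hydroxy-14-oxogermacra-1(10),4,11(13)-trien-6,12-olide (CNP0173211.3)
Conditions: HF·pyridine, pyridine/THF, 0 °C to rt
Reagents that add atoms: none
Why: Fluoride-mediated desilylation under buffered acidic conditions frees the C15 alcohol without base, so that the enal, the angelate and the methylene lactone should survive.

Compound list
1 | prop-2-yn-1-ol (propargyl alcohol) | C#CCO | starting material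
2 | tert-butyl(diphenyl)(prop-2-yn-1-yloxy)silane | C#CCO[Si](c1ccccc1)(c1ccccc1)C(C)(C)C | intermediate
3 | pent-4-en-1-ol | C=CCCCO | starting material
4 | 1-methoxy-4-[(pent-4-en-1-yloxy)methyl]benzene | C=CCCCOCc1ccc(OC)cc1 | intermediate
5 | (E)-6-[(4-methoxybenzyl)oxy]hex-2-enal | O=C/C=C/CCCOCc1ccc(OC)cc1 | intermediate
6 | lithium alkynide of 2 [lithium 3-[(tert-butyldiphenylsilyl)oxy]prop-1-yn-1-ide] | [Li]C#CCO[Si](c1ccccc1)(c1ccccc1)C(C)(C)C | intermediate
7 | racemic (E)-1-[(tert-butyldiphenylsilyl)oxy]-9-[(4-methoxybenzyl)oxy]non-5-en-2-yn-4-ol | OC(C#CCO[Si](c1ccccc1)(c1ccccc1)C(C)(C)C)/C=C/CCCOCc1ccc(OC)cc1 | intermediate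
8 | racemic sodium alanate of 7: aluminium bound to O4, to C2 of the new alkene (five-membered O–Al–C=C–C ring) and to two 2-methoxyethoxy groups | [Na+].COCCO[Al-]1(OCCOC)OC(/C=C/CCCOCc2ccc(OC)cc2)C=C1CO[Si](c1ccccc1)(c1ccccc1)C(C)(C)C | intermediate
9 | racemic (2Z,5E)-1-[(tert-butyldiphenylsilyl)oxy]-2-iodo-9-[(4-methoxybenzyl)oxy]nona-2,5-dien-4-ol | OC(/C=C(\I)CO[Si](c1ccccc1)(c1ccccc1)C(C)(C)C)/C=C/CCCOCc1ccc(OC)cc1 | intermediate
10 | 3,3-dimethoxyprop-1-ene (acrolein dimethyl acetal) | C=CC(OC)OC | starting material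
11 | 9-(3,3-dimethoxypropyl)-9-borabicyclo[3.3.1]nonane | COC(OC)CCB1C2CCCC1CCC2 | intermediate
12 | racemic (4E,7E)-4-{[(tert-butyldiphenylsilyl)oxy]methyl}-1,1-dimethoxy-11-[(4-methoxybenzyl)oxy]undeca-4,7-dien-6-ol | OC(/C=C(/CO[Si](c1ccccc1)(c1ccccc1)C(C)(C)C)CCC(OC)OC)/C=C/CCCOCc1ccc(OC)cc1 | intermediate
13 | (4E,6S,7S,8S)-4-{[(tert-butyldiphenylsilyl)oxy]methyl}-7,8-epoxy-1,1-dimethoxy-11-[(4-methoxybenzyl)oxy]undec-4-en-6-ol | O[C@@H](/C=C(/CO[Si](c1ccccc1)(c1ccccc1)C(C)(C)C)CCC(OC)OC)[C@@H]1O[C@H]1CCCOCc1ccc(OC)cc1 | intermediate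
14 | 2-(diethoxyphosphoryl)acetic acid (diethylphosphonoacetic acid) | OC(=O)CP(=O)(OCC)OCC | starting material
15 | (4E,6R,7R,8S)-4-{[(tert-butyldiphenylsilyl)oxy]methyl}-7,8-epoxy-1,1-dimethoxy-11-[(4-methoxybenzyl)oxy]undec-4-en-6-yl 2-(diethoxyphosphoryl)acetate (key-step precursor) | CCOP(=O)(OCC)CC(=O)O[C@H](/C=C(/CO[Si](c1ccccc1)(c1ccccc1)C(C)(C)C)CCC(OC)OC)[C@@H]1O[C@H]1CCCOCc1ccc(OC)cc1 | intermediate
16 | (4S,5R)-3-(diethoxyphosphoryl)-5-[(1E)-2-{[(tert-butyldiphenylsilyl)oxy]methyl}-5,5-dimethoxypent-1-en-1-yl]-4-{(1S)-1-hydroxy-4-[(4-methoxybenzyl)oxy]butyl}oxolan-2-one (C3 epimers) | CCOP(=O)(OCC)C1C(=O)O[C@H](/C=C(/CO[Si](c2ccccc2)(c2ccccc2)C(C)(C)C)CCC(OC)OC)[C@@H]1[C@@H](O)CCCOCc1ccc(OC)cc1 | intermediate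
17 | (4S,5R)-5-[(1E)-2-{[(tert-butyldiphenylsilyl)oxy]methyl}-5,5-dimethoxypent-1-en-1-yl]-4-{(1S)-1-hydroxy-4-[(4-methoxybenzyl)oxy]butyl}-3-methylideneoxolan-2-one (key-step product; 6R,7S,8S) | C=C1C(=O)O[C@H](/C=C(/CO[Si](c2ccccc2)(c2ccccc2)C(C)(C)C)CCC(OC)OC)[C@@H]1[C@@H](O)CCCOCc1ccc(OC)cc1 | intermediate
18 | (Z)-2-methylbut-2-enoic acid (angelic acid) | C/C=C(/C)C(=O)O | starting material
19 | (Z)-2-methylbut-2-enoic 2,4,6-trichlorobenzoic anhydride | C/C=C(/C)C(=O)OC(=O)c1c(Cl)cc(Cl)cc1Cl | intermediate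
20 | (1S)-1-[(2R,3S)-2-[(1E)-2-{[(tert-butyldiphenylsilyl)oxy]methyl}-5,5-dimethoxypent-1-en-1-yl]-4-methylidene-5-oxooxolan-3-yl]-4-[(4-methoxybenzyl)oxy]butyl (2Z)-2-methylbut-2-enoate | C=C1C(=O)O[C@H](/C=C(/CO[Si](c2ccccc2)(c2ccccc2)C(C)(C)C)CCC(OC)OC)[C@@H]1[C@@H](OC(=O)/C(C)=C\C)CCCOCc1ccc(OC)cc1 | intermediate
21 | (1S)-1-[(2R,3S)-2-[(1E)-2-{[(tert-butyldiphenylsilyl)oxy]methyl}-5,5-dimethoxypent-1-en-1-yl]-4-methylidene-5-oxooxolan-3-yl]-4-hydroxybutyl (2Z)-2-methylbut-2-enoate | C=C1C(=O)O[C@H](/C=C(/CO[Si](c2ccccc2)(c2ccccc2)C(C)(C)C)CCC(OC)OC)[C@@H]1[C@@H](OC(=O)/C(C)=C\C)CCCO | intermediate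
22 | (1S)-1-[(2R,3S)-2-[(1E)-2-{[(tert-butyldiphenylsilyl)oxy]methyl}-5,5-dimethoxypent-1-en-1-yl]-4-methylidene-5-oxooxolan-3-yl]-4-oxobutyl (2Z)-2-methylbut-2-enoate | C=C1C(=O)O[C@H](/C=C(/CO[Si](c2ccccc2)(c2ccccc2)C(C)(C)C)CCC(OC)OC)[C@@H]1[C@@H](OC(=O)/C(C)=C\C)CCC=O | intermediate
23 | (1S)-4-[(tert-butyldimethylsilyl)oxy]-1-[(2R,3S)-2-[(1E)-2-{[(tert-butyldiphenylsilyl)oxy]methyl}-5,5-dimethoxypent-1-en-1-yl]-4-methylidene-5-oxooxolan-3-yl]but-3-en-1-yl (2Z)-2-methylbut-2-enoate (E/Z mixture at the enol ether) | C=C1C(=O)O[C@H](/C=C(/CO[Si](c2ccccc2)(c2ccccc2)C(C)(C)C)CCC(OC)OC)[C@@H]1[C@@H](OC(=O)/C(C)=C\C)CC=CO[Si](C)(C)C(C)(C)C | intermediate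
24 | (4E,6R,7S,8S)-8-angeloyloxy-15-[(tert-butyldiphenylsilyl)oxy]-1-methoxy-14-oxogermacra-4,11(13)-dien-6,12-olide (mixture of C1 and C10 epimers) | C=C1C(=O)O[C@@H]2/C=C(/CO[Si](c3ccccc3)(c3ccccc3)C(C)(C)C)CCC(OC)C(C=O)C[C@H](OC(=O)/C(C)=C\C)[C@H]12 | intermediate
25 | (1(10)E,4E,6R,7S,8S)-8-angeloyloxy-15-[(tert-butyldiphenylsilyl)oxy]-14-oxogermacra-1(10),4,11(13)-trien-6,12-olide | C=C1C(=O)O[C@@H]2/C=C(/CO[Si](c3ccccc3)(c3ccccc3)C(C)(C)C)CC/C=C(/C=O)C[C@H](OC(=O)/C(C)=C\C)[C@H]12 | intermediate
26 | (1(10)E,4E,6R,7S,8S)-8-angeloyloxy-15-hydroxy-14-oxogermacra-1(10),4,11(13)-trien-6,12-olide (CNP0173211.3) | C=C1C(=O)O[C@@H]2/C=C(/CO)CC/C=C(/C=O)C[C@H](OC(=O)/C(C)=C\C)[C@H]12 | target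

Total step count: 15. Longest linear sequence: 14 steps (pent-4-en-1-ol 3 to the target 26, steps 2 to 15).

Steps most likely to fail

1. Step 9 (key step). The ester tether must leave its preferred s-cis conformation and the phosphonate-stabilised carbanion is a weak nucleophile, so ring closure may be slow. Opening at C8 to the six-membered lactone could then compete, as could attack of the liberated C8 alkoxide on phosphorus or on the lactone carbonyl (migration of the lactone to O8), or incomplete methylenation. The fallback sets out from 13 and returns at 17; it replaces the phosphonate and the Horner–Wadsworth–Emmons step by a malonate and a decarboxylative methylenation. Mitsunobu esterification of 13 with allyl hydrogen malonate (PPh3, DIAD) gives, with the same inversion at C6, the allyl malonate F1. A catalytic amount of NaH in THF lets the malonate carbanion, the classical carbon nucleophile for epoxides, open the epoxide at C7 to the allyl lactone carboxylate F2. Pd(PPh3)4 and morpholine remove the allyl group to give the lactone acid F3. Aqueous formaldehyde and diethylamine (Mannich reaction with decarboxylation) convert F3 into 17.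

2. Step 14. Intermolecular aldol addition (oligomerisation) may outpace closure of the ten-membered ring, the oxocarbenium ion may be intercepted by the C4=C5 olefin or by the O15 ether oxygen, or the enol ether may be hydrolysed before it reacts. The fallback sets out from 23 and returns at 25; it closes C1=C10 by an intramolecular Wittig reaction of a formyl-stabilised ylide that is made without any non-stabilised ylide. NBS (THF, −78 °C) converts 23 into the alpha-bromo aldehyde F4. PPh3 (toluene, rt) displaces bromide and aqueous NaHCO3 deprotonates the phosphonium salt to the formyl ylide F5. Aqueous oxalic acid, then NaHCO3, hydrolyses the C1 acetal to the ylide aldehyde F6. Heating F6 in toluene at high dilution should give 25.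

3. Step 7. The mismatched (6S)-enantiomer may be epoxidised at C4=C5 or at C7=C8 at a rate that is not negligible, which would lower the enantiomeric purity of 13 or contaminate it with regioisomeric epoxides; the bis-allylic alcohol may also ionise on the Lewis acidic titanium. The fallback sets out from 7 and returns at 13; the resolution is moved to the stage where only one olefin is present and is done by recovery of the slow enantiomer. Sharpless kinetic resolution of 7 with D-(−)-diisopropyl tartrate, Ti(OiPr)4 and t-BuOOH (0.6 equiv) consumes the (4S)-enantiomer (the alkyne is inert) and leaves the (4R)-enynol F7. The conditions of steps 5 and 6 convert F7 into the (4R)-iodo dienol F8 and then the (6R)-dienol F9. Epoxidation of F9 with L-(+)-diisopropyl tartrate, Ti(OiPr)4 and excess t-BuOOH is then a matched, reagent-controlled reaction of a single enantiomer and should give 13.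

Further compounds
F1 | step 9 | allyl (4E,6R,7R,8S)-4-{[(tert-butyldiphenylsilyl)oxy]methyl}-7,8-epoxy-1,1-dimethoxy-11-[(4-methoxybenzyl)oxy]undec-4-en-6-yl propanedioate | C=CCOC(=O)CC(=O)O[C@H](/C=C(/CO[Si](c1ccccc1)(c1ccccc1)C(C)(C)C)CCC(OC)OC)[C@@H]1O[C@H]1CCCOCc1ccc(OC)cc1
F2 | step 9 | allyl (4S,5R)-5-[(1E)-2-{[(tert-butyldiphenylsilyl)oxy]methyl}-5,5-dimethoxypent-1-en-1-yl]-4-{(1S)-1-hydroxy-4-[(4-methoxybenzyl)oxy]butyl}-2-oxooxolane-3-carboxylate (C3 epimers) | C=CCOC(=O)C1C(=O)O[C@H](/C=C(/CO[Si](c2ccccc2)(c2ccccc2)C(C)(C)C)CCC(OC)OC)[C@@H]1[C@@H](O)CCCOCc1ccc(OC)cc1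
F3 | step 9 | (4S,5R)-5-[(1E)-2-{[(tert-butyldiphenylsilyl)oxy]methyl}-5,5-dimethoxypent-1-en-1-yl]-4-{(1S)-1-hydroxy-4-[(4-methoxybenzyl)oxy]butyl}-2-oxooxolane-3-carboxylic acid (C3 epimers) | OC(=O)C1C(=O)O[C@H](/C=C(/CO[Si](c2ccccc2)(c2ccccc2)C(C)(C)C)CCC(OC)OC)[C@@H]1[C@@H](O)CCCOCc1ccc(OC)cc1
F4 | step 14 | (1S)-3-bromo-1-[(2R,3S)-2-[(1E)-2-{[(tert-butyldiphenylsilyl)oxy]methyl}-5,5-dimethoxypent-1-en-1-yl]-4-methylidene-5-oxooxolan-3-yl]-4-oxobutyl (2Z)-2-methylbut-2-enoate (C3 epimers of the butyl chain) | C=C1C(=O)O[C@H](/C=C(/CO[Si](c2ccccc2)(c2ccccc2)C(C)(C)C)CCC(OC)OC)[C@@H]1[C@@H](OC(=O)/C(C)=C\C)CC(Br)C=O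
F5 | step 14 | (1S)-1-[(2R,3S)-2-[(1E)-2-{[(tert-butyldiphenylsilyl)oxy]methyl}-5,5-dimethoxypent-1-en-1-yl]-4-methylidene-5-oxooxolan-3-yl]-4-oxo-3-(triphenylphosphoranylidene)butyl (2Z)-2-methylbut-2-enoate | C=C1C(=O)O[C@H](/C=C(/CO[Si](c2ccccc2)(c2ccccc2)C(C)(C)C)CCC(OC)OC)[C@@H]1[C@@H](OC(=O)/C(C)=C\C)CC(C=O)=P(c1ccccc1)(c1ccccc1)c1ccccc1
F6 | step 14 | (1S)-1-[(2R,3S)-2-[(1E)-2-{[(tert-butyldiphenylsilyl)oxy]methyl}-5-oxopent-1-en-1-yl]-4-methylidene-5-oxooxolan-3-yl]-4-oxo-3-(triphenylphosphoranylidene)butyl (2Z)-2-methylbut-2-enoate | C=C1C(=O)O[C@H](/C=C(/CO[Si](c2ccccc2)(c2ccccc2)C(C)(C)C)CCC=O)[C@@H]1[C@@H](OC(=O)/C(C)=C\C)CC(C=O)=P(c1ccccc1)(c1ccccc1)c1ccccc1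
F7 | step 7 | (4R,5E)-1-[(tert-butyldiphenylsilyl)oxy]-9-[(4-methoxybenzyl)oxy]non-5-en-2-yn-4-ol | O[C@@H](C#CCO[Si](c1ccccc1)(c1ccccc1)C(C)(C)C)/C=C/CCCOCc1ccc(OC)cc1
F8 | step 7 | (2Z,4R,5E)-1-[(tert-butyldiphenylsilyl)oxy]-2-iodo-9-[(4-methoxybenzyl)oxy]nona-2,5-dien-4-ol | O[C@@H](/C=C(\I)CO[Si](c1ccccc1)(c1ccccc1)C(C)(C)C)/C=C/CCCOCc1ccc(OC)cc1
F9 | step 7 | (4E,6R,7E)-4-{[(tert-butyldiphenylsilyl)oxy]methyl}-1,1-dimethoxy-11-[(4-methoxybenzyl)oxy]undeca-4,7-dien-6-ol | O[C@@H](/C=C(/CO[Si](c1ccccc1)(c1ccccc1)C(C)(C)C)CCC(OC)OC)/C=C/CCCOCc1ccc(OC)cc1
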